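**Strategy.** Everything rests on reading the γ-oxygenated enone of the six-membered carbocycle (O=C6–C1=C2–C3–O; C7 is the CH2O carbon on C1) as an opened 1,4-endoperoxide. Sensitised singlet oxygen adds across C3 and C6 of the ring diene C6=C1–C2=C3, forming both C–O bonds, the 2,3-dioxabicyclo[2.2.2]octene and the C1=C2 alkene in one operation; amine-induced opening then gives the C6 ketone and C3 carbinol without any change in overall oxidation level. The precursor is (S)-(4-isopropylcyclohexa-1,5-dien-1-yl)methyl tiglate, a 7-acyloxy-α-phellandrene, made from 4-isopropylcyclohexanone through (S)-cryptone and its dienyl triflate. Tigloylation at C3 and acetoxylation at C5, trans to isopropyl, finish the target.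

Key step: step 7

Numbering used throughout: C1 carries the C7 methylene, C2 is the ring CH=, C3 carries the ring tiglate, C4 the isopropyl group, C5 the acetate, and C6 is the ketone carbon. The target is (3S,4S,5R): C3–O cis to isopropyl, C5–O trans to isopropyl.

Assumption: the sense of the chiral-amide deprotonation of 1 is taken to follow that known for 4-tert-butylcyclohexanone; if it proves opposite, the antipodal amide is used and nothing else changes.

**Step 1**
Reactants: 1 4-isopropylcyclohexanone
Product: 3 (R)-4-isopropyl-1-(trimethylsilyloxy)cyclohex-1-ene, via lithium enolate 2 (not isolated)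
Conditions: (S,S)-[PhCH(Me)]2NLi (from the amine, n-BuLi), TMSCl (in situ), THF, −78 °C
Reagents that add atoms: chlorotrimethylsilane, C[Si](C)(C)Cl
Why: Asymmetric deprotonation of a prochiral 4-substituted cyclohexanone by a C2-symmetric chiral lithium amide with internal silyl quench should discriminate the two enantiotopic axial α-hydrogens, which breaks the mirror symmetry and makes C4 a stereocentre of (R) configuration in 3; the low temperature and the TMSCl present from the start should keep the enantiomeric purity high.

**Step 2**
Reactants: 3 (R)-4-isopropyl-1-(trimethylsilyloxy)cyclohex-1-ene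
Product: 4 (S)-4-isopropylcyclohex-2-en-1-one ((S)-cryptone)
Conditions: Pd(OAc)2 (1.05 equiv), MeCN, rt
Reagents that add atoms: none
Why: Saegusa–Ito oxidation, in which the enol silane passes to an oxa-π-allyl palladium acetate and β-hydride elimination from C3 gives the enone under neutral conditions that should leave the γ-stereocentre C4 untouched (same spatial arrangement, descriptor changes to S by priority only).

**Step 3**
Reactants: 4 (S)-4-isopropylcyclohex-2-en-1-one
Product: 6 (S)-4-isopropylcyclohexa-1,5-dien-1-yl trifluoromethanesulfonate, via lithium dienolate 5 (not isolated)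
Conditions: LiN(i-Pr)2, THF, −78 °C; PhNTf2, −78 °C to 0 °C
Reagents that add atoms: N-phenylbis(trifluoromethanesulfonimide), O=S(=O)(N(c1ccccc1)S(=O)(=O)C(F)(F)F)C(F)(F)F
Why: Kinetic α′-deprotonation at C6 by the hindered amide gives the cross-conjugated dienolate, which PhNTf2 triflates on oxygen (enol triflate formation); the γ-hydrogen at C4 is not removed under these irreversible conditions, so the stereocentre should survive.

**Step 4**
Reactants: 6 (S)-4-isopropylcyclohexa-1,5-dien-1-yl trifluoromethanesulfonate
Product: 7 methyl (S)-4-isopropylcyclohexa-1,5-diene-1-carboxylate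
Conditions: CO (1 atm), Pd(OAc)2 (5 mol%), PPh3 (10 mol%), Et3N, MeOH–DMF, rt to 40 °C
Reagents that add atoms: carbon monoxide, [C-]#[O+]; methanol, CO
Why: Palladium-catalysed alkoxycarbonylation of an alkenyl triflate (oxidative addition to zerovalent palladium formed in situ, CO insertion, methanolysis of the acyl complex) is reliable for dienyl triflates, and the mild temperature should keep the diene in place.

**Step 5**
Reactants: 7 methyl (S)-4-isopropylcyclohexa-1,5-diene-1-carboxylate
Product: 8 [(S)-4-isopropylcyclohexa-1,5-dien-1-yl]methanol
Conditions: i-Bu2AlH (2.2 equiv), CH2Cl2, −78 °C to 0 °C; aq. potassium sodium tartrate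
Reagents that add atoms: none
Why: 1,2-Reduction of the conjugated ester by the aluminium hydride should stop cleanly at the primary dienyl alcohol without touching the diene.

**Step 6**
Reactants: 8 [(S)-4-isopropylcyclohexa-1,5-dien-1-yl]methanol; 9 tiglic acid
Product: 10 [(4S)-4-isopropylcyclohexa-1,5-dien-1-yl]methyl (E)-2-methylbut-2-enoate
Conditions: DCC, DMAP (cat.), CH2Cl2, 0 °C to rt
Reagents that add atoms: tiglic acid (9), C/C=C(\C)C(=O)O
Why: Steglich esterification of an unhindered primary allylic alcohol runs near neutrality, which avoids acid that could ionise the dienyl carbinol, and the (E)-enoate, being the thermodynamically preferred isomer, should keep its geometry.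

**Step 7**
Reactants: 10 [(4S)-4-isopropylcyclohexa-1,5-dien-1-yl]methyl (E)-2-methylbut-2-enoate; 11 dioxygen
Product: 12 [(1R,4S,7S)-7-isopropyl-2,3-dioxabicyclo[2.2.2]oct-5-en-5-yl]methyl (E)-2-methylbut-2-enoate (peroxide bridge syn to isopropyl)
Conditions: O2, tetraphenylporphyrin (cat.), visible light (LED), CH2Cl2, −20 °C
Reagents that add atoms: dioxygen (11), O=O
Why: Singlet oxygen, generated by energy transfer from the porphyrin triplet, adds suprafacially to the ring-locked s-cis diene C6=C1–C2=C3 in a concerted [4+2] cycloaddition, forming the C3–O and C6–O bonds and moving the alkene to C1=C2. The closest known reaction type is the photooxygenation of α-phellandrene and other cyclohexa-1,3-dienes to 2,3-dioxabicyclo[2.2.2]oct-5-enes. The six-membered 1,2-dioxene ring (C3–O–O–C6–C1=C2) is closed by cycloaddition, both of its new bonds forming in the same event at the diene termini. C3 and C6 are created together and must be cis to each other because the addition is suprafacial; their sense relative to C4 is decided by the diene face attacked, and 12 arises from attack on the face carrying the C4 isopropyl group, which is accessible when that group sits pseudoequatorial. The step needs chemoselectivity for [4+2] addition over ene reaction and for the diene over the electron-poor tiglate alkene, which the locked s-cis geometry and the deactivated enoate secure, while the low triplet energy of the porphyrin should leave the (E)-enoate geometry untouched. Facial selectivity is not secured by the substrate, so 12 is expected alongside its anti diastereomer, from which it is separated by chromatography and which is brought to 14 by the inversion sequence given among the fallbacks.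

**Step 8**
Reactants: 12 [(1R,4S,7S)-7-isopropyl-2,3-dioxabicyclo[2.2.2]oct-5-en-5-yl]methyl (E)-2-methylbut-2-enoate
Product: 13 [(3R,4S)-3-hydroxy-4-isopropyl-6-oxocyclohex-1-en-1-yl]methyl (E)-2-methylbut-2-enoate (hydroxyl cis to isopropyl)
Conditions: Et3N (1.2 equiv), CH2Cl2, 0 °C to rt
Reagents that add atoms: none
Why: Kornblum–DeLaMare rearrangement, in which the amine should remove the C6 bridgehead hydrogen (flanked by the C5 methylene and more accessible than the C3 hydrogen next to the isopropyl-bearing C4) as the O–O bond breaks, giving the C6 ketone conjugated with C1=C2 and the C3 carbinol, whose C–O bond is never broken so its cis relation to isopropyl is kept.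

**Step 9**
Reactants: 13 [(3R,4S)-3-hydroxy-4-isopropyl-6-oxocyclohex-1-en-1-yl]methyl (E)-2-methylbut-2-enoate; 9 tiglic acid
Product: 14 [(3R,4S)-4-isopropyl-3-{[(E)-2-methylbut-2-enoyl]oxy}-6-oxocyclohex-1-en-1-yl]methyl (E)-2-methylbut-2-enoate (ring tiglate cis to isopropyl)
Conditions: DCC, DMAP (0.2 equiv), CH2Cl2, 0 °C to rt
Reagents that add atoms: tiglic acid (9), C/C=C(\C)C(=O)O
Why: Steglich esterification acylates the secondary allylic oxygen without breaking the C3–O bond, so the configuration is retained, and the near-neutral medium spares the base-sensitive γ-hydroxy enone; any reversible allylic exchange of the C7 ester induced by DMAP is degenerate because tiglate is the only carboxylate present.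

**Step 10**
Reactants: 14 [(3R,4S)-4-isopropyl-3-{[(E)-2-methylbut-2-enoyl]oxy}-6-oxocyclohex-1-en-1-yl]methyl (E)-2-methylbut-2-enoate
Product: 15 [(3S,4S,5R)-5-acetoxy-4-isopropyl-3-{[(E)-2-methylbut-2-enoyl]oxy}-6-oxocyclohex-1-en-1-yl]methyl (E)-2-methylbut-2-enoate (target)
Conditions: Mn(OAc)3·2H2O (3 equiv), PhH–AcOH (10:1), 80 °C
Reagents that add atoms: manganese triacetate dihydrate, CC(=O)[O-].CC(=O)[O-].CC(=O)[O-].[Mn+3].O.O
Why: α′-Acetoxylation of an enone with Mn(OAc)3, in which the trivalent-manganese enolate formed at C5 should pass an acetate ligand to the face opposite the C4 isopropyl and C3 tiglate groups (both on the same face), setting C5 with the acetate trans to isopropyl, which is also the thermodynamically preferred diequatorial arrangement.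

**Compound list**
1 | 4-isopropylcyclohexanone | CC(C)C1CCC(=O)CC1 | starting material
2 | lithium (R)-4-isopropylcyclohex-1-en-1-olate | [Li+].[O-]C1=CC[C@H](C(C)C)CC1 | intermediate (not isolated)
3 | (R)-4-isopropyl-1-(trimethylsilyloxy)cyclohex-1-ene | C[Si](C)(C)OC1=CC[C@H](C(C)C)CC1 | intermediate
4 | (S)-4-isopropylcyclohex-2-en-1-one ((S)-cryptone) | O=C1C=C[C@H](C(C)C)CC1 | intermediate
5 | lithium (S)-4-isopropylcyclohexa-1,5-dien-1-olate | [Li+].[O-]C1=CC[C@@H](C(C)C)C=C1 | intermediate (not isolated)
6 | (S)-4-isopropylcyclohexa-1,5-dien-1-yl trifluoromethanesulfonate | O=S(=O)(OC1=CC[C@@H](C(C)C)C=C1)C(F)(F)F | intermediate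
7 | methyl (S)-4-isopropylcyclohexa-1,5-diene-1-carboxylate | COC(=O)C1=CC[C@@H](C(C)C)C=C1 | intermediate
8 | [(S)-4-isopropylcyclohexa-1,5-dien-1-yl]methanol | OCC1=CC[C@@H](C(C)C)C=C1 | intermediate
9 | tiglic acid, (E)-2-methylbut-2-enoic acid | C/C=C(\C)C(=O)O | starting material
10 | [(4S)-4-isopropylcyclohexa-1,5-dien-1-yl]methyl (E)-2-methylbut-2-enoate | C/C=C(\C)C(=O)OCC1=CC[C@@H](C(C)C)C=C1 | intermediate
11 | dioxygen | O=O | starting material
12 | [(1R,4S,7S)-7-isopropyl-2,3-dioxabicyclo[2.2.2]oct-5-en-5-yl]methyl (E)-2-methylbut-2-enoate, peroxide syn to isopropyl | C/C=C(\C)C(=O)OCC1=C[C@H]2[C@H](C(C)C)C[C@@H]1OO2 | intermediate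
13 | [(3R,4S)-3-hydroxy-4-isopropyl-6-oxocyclohex-1-en-1-yl]methyl (E)-2-methylbut-2-enoate | C/C=C(\C)C(=O)OCC1=C[C@H](O)[C@H](C(C)C)CC1=O | intermediate
14 | [(3R,4S)-4-isopropyl-3-{[(E)-2-methylbut-2-enoyl]oxy}-6-oxocyclohex-1-en-1-yl]methyl (E)-2-methylbut-2-enoate | C/C=C(\C)C(=O)OCC1=C[C@H](OC(=O)/C(C)=C/C)[C@H](C(C)C)CC1=O | intermediate
15 | [(3S,4S,5R)-5-acetoxy-4-isopropyl-3-{[(E)-2-methylbut-2-enoyl]oxy}-6-oxocyclohex-1-en-1-yl]methyl (E)-2-methylbut-2-enoate | C/C=C(\C)C(=O)OCC1=C[C@H](OC(=O)/C(C)=C/C)[C@H](C(C)C)[C@@H](OC(C)=O)C1=O | target

Total step count: 10. Longest linear sequence: 10 steps (1 to 15).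

**Steps most likely to fail**

1. Step 7, face selection in the cycloaddition. Attack of singlet oxygen on the diene face away from the C4 isopropyl group may dominate, so that little of the syn adduct forms; ene hydroperoxidation and aromatisation are lesser drains. The fallback sets out from 10 and returns at 14. The same photooxygenation of 10 is harvested for the anti endoperoxide F1. Et3N in CH2Cl2 opens it, as in step 8, to the trans hydroxy enone F2. F2 is then esterified with tiglic acid 9 under Mitsunobu conditions (PPh3, DIAD, betaine preformed at 0 °C, THF); SN2 displacement of the activated allylic C3 oxygen inverts that centre and should deliver 14. Preforming the betaine keeps free phosphine away from the enone.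

2. Step 8, regiocontrol of the bridgehead deprotonation. The amine may take the C3 hydrogen instead of the C6 hydrogen, giving the transposed hydroxy enone, or the γ-hydroxy enone may isomerise onward to a 1,4-dione on prolonged exposure to base. The fallback sets out from 12 and returns at 13, and removes base from the sequence. Thiourea in MeOH at rt reduces the O–O bond to the cis enediol F3. MnO2 in CH2Cl2 should then oxidise the C6 allylic carbinol in preference to the C3 carbinol: C6 is the less hindered of the two, and with isopropyl equatorial its C–H bond is pseudoaxial and aligned with the alkene π system. This gives 13.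

3. Step 10, chemoselectivity and facial control of the hot oxidation. Elimination or aromatisation of the densely acyloxylated enone at 80 °C, or incomplete face discrimination at C5, may erode the last step. The fallback sets out from 14 and returns at 15, and separates enolisation, oxygenation and acetylation. Kinetic α′-enolisation and silylation (LiN(SiMe3)2, TMSCl, THF, −78 °C) should give the cross-conjugated trimethylsilyl dienol ether F4. Rubottom oxidation with dimethyldioxirane in acetone at −78 °C should epoxidise the electron-rich C5=C6 enol ether anti to the isopropyl group; a buffered aqueous work-up then releases the α′-hydroxy enone F5. Acetylation (Ac2O, pyridine, 0 °C) gives 15.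

**Further compounds**
F1 | step 7 | [(1S,4R,7S)-7-isopropyl-2,3-dioxabicyclo[2.2.2]oct-5-en-5-yl]methyl (E)-2-methylbut-2-enoate, peroxide anti to isopropyl | C/C=C(\C)C(=O)OCC1=C[C@@H]2[C@H](C(C)C)C[C@H]1OO2
F2 | step 7 | [(3S,4S)-3-hydroxy-4-isopropyl-6-oxocyclohex-1-en-1-yl]methyl (E)-2-methylbut-2-enoate, hydroxyl trans to isopropyl | C/C=C(\C)C(=O)OCC1=C[C@@H](O)[C@H](C(C)C)CC1=O
F3 | step 8 | [(3R,4S,6S)-3,6-dihydroxy-4-isopropylcyclohex-1-en-1-yl]methyl (E)-2-methylbut-2-enoate, both hydroxyls cis to isopropyl | C/C=C(\C)C(=O)OCC1=C[C@H](O)[C@H](C(C)C)C[C@@H]1O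
F4 | step 10 | [(3R,4R)-4-isopropyl-3-{[(E)-2-methylbut-2-enoyl]oxy}-6-(trimethylsilyloxy)cyclohexa-1,5-dien-1-yl]methyl (E)-2-methylbut-2-enoate | C/C=C(\C)C(=O)OCC1=C[C@H](OC(=O)/C(C)=C/C)[C@H](C(C)C)C=C1O[Si](C)(C)C
F5 | step 10 | [(3S,4R,5R)-5-hydroxy-4-isopropyl-3-{[(E)-2-methylbut-2-enoyl]oxy}-6-oxocyclohex-1-en-1-yl]methyl (E)-2-methylbut-2-enoate | C/C=C(\C)C(=O)OCC1=C[C@H](OC(=O)/C(C)=C/C)[C@H](C(C)C)[C@@H](O)C1=O
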